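**Strategy.** The route rests on disconnecting the C3–C4 bond of the oxolan-2-one ring, between the benzylidene-bearing α-carbon C3 and the stereogenic β-carbon C4. In the open-chain 3-(3,4,5-trimethoxyphenyl)propyl diazoacetate, C4 is a prochiral methylene whose two enantiotopic hydrogens stand in a 1,5-relationship to the diazo carbon, the future C3. A chiral dirhodium carboxamidate converts that carbon into a carbene that inserts into one of these C–H bonds, which closes the lactone and sets C4 as (S) in one operation from an achiral ester. The (E)-4-hydroxy-3,5-dimethoxybenzylidene unit is then installed at C3 by aldol addition of silyl-protected syringaldehyde and E1cB dehydration.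

Key step: step 4

Assumption: the 4R-configured MPPIM ligand set is taken to deliver (R)-4-benzyl lactones in this substrate class, so the 4S catalyst is specified for the (S) series; should the sense be the reverse, the antipodal catalyst is used with no other change.

**Step 1**
Reactants: 1 3-(3,4,5-trimethoxyphenyl)propanoic acid
Product: 2 3-(3,4,5-trimethoxyphenyl)propan-1-ol
Conditions: BH3·THF, THF, 0 °C to rt; MeOH quench, aqueous work-up
Reagents that add atoms: none
Why: Borane reduces the carboxylic acid chemoselectively through its acyloxyborane to the primary alcohol and leaves the aryl methyl ethers untouched (borane reduction of a carboxylic acid).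

**Step 2**
Reactants: 2 3-(3,4,5-trimethoxyphenyl)propan-1-ol
Product: 3 3-(3,4,5-trimethoxyphenyl)propyl 2-bromoacetate
Conditions: BrCH2COBr, NaHCO3, MeCN, 0 °C to rt
Reagents that add atoms: bromoacetyl bromide, BrCC(Br)=O
Why: The primary alcohol is acylated at the acyl bromide much faster than it displaces the alkyl bromide, and NaHCO3 takes up the HBr (O-acylation).

**Step 3**
Reactants: 3 3-(3,4,5-trimethoxyphenyl)propyl 2-bromoacetate
Product: 6 3-(3,4,5-trimethoxyphenyl)propyl 2-diazoacetate, via N-alkylated ditosylhydrazide 4 (not isolated), via glyoxylate tosylhydrazone 5 (not isolated)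
Conditions: TsNHNHTs, DBU, THF, 0 °C
Reagents that add atoms: N,N'-ditosylhydrazine, Cc1ccc(cc1)S(=O)(=O)NNS(=O)(=O)c1ccc(C)cc1
Why: The ditosylhydrazine anion is alkylated by the α-bromo ester (SN2) to 4, DBU-induced loss of sulfinate gives tosylhydrazone 5, and a second base-induced loss of sulfinate of the Bamford–Stevens type gives the diazoacetate under conditions mild enough for the ester.

**Step 4**
Reactants: 6 3-(3,4,5-trimethoxyphenyl)propyl 2-diazoacetate
Product: 7 (4S)-4-(3,4,5-trimethoxybenzyl)oxolan-2-one
Conditions: Rh2(4S-MPPIM)4 (1 mol %; MPPIM = methyl 2-oxo-1-(3-phenylpropanoyl)imidazolidine-4-carboxylate), CH2Cl2, reflux, slow syringe-pump addition of 6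
Reagents that add atoms: none
Why: The divalent rhodium dimer Rh2(4S-MPPIM)4 extrudes N2 from 6 to give an electrophilic rhodium-bound carbene, whose carbon inserts through a concerted, hydride-transfer-like three-centre transition state into a C–H bond of the chain methylene C2' (the carbon β to the ester oxygen), which forms the C3–C4 bond of the lactone. The closest known reaction type is the enantioselective intramolecular C–H insertion of diazoacetates of primary 3-arylpropyl alcohols catalysed by chiral dirhodium carboxamidates. The oxolan-2-one ring closes by 1,5-insertion through a five-membered cyclic transition state made up of the carbene carbon, the carbonyl carbon, the ester oxygen, C1' and C2'. The new stereocentre C4 is set by catalyst control alone: the ester arms of the four imidazolidinone ligands around the axial carbene site distinguish the two enantiotopic hydrogens at C2', and the 4S ligand set is chosen to lead to the (S) lactone. The step needs site selectivity for C2'–H over the benzylic C3'–H (six-membered ring) and the O–CH2 hydrogens (strained four-membered ring), which the C(=O)–O–CH2 tether and the strong preference of the weakly electrophilic carboxamidate carbene for five-membered closure should secure, while the arene is too remote for aromatic cycloaddition. Slow addition of 6 should keep carbene dimerisation low.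

**Step 5**
Reactants: 8 syringaldehyde (4-hydroxy-3,5-dimethoxybenzaldehyde)
Product: 9 4-(tert-butyldimethylsilyloxy)-3,5-dimethoxybenzaldehyde
Conditions: TBSCl, imidazole, DMF, rt
Reagents that add atoms: tert-butyldimethylsilyl chloride, CC(C)(C)[Si](C)(C)Cl
Why: Imidazole-promoted silylation masks the acidic phenol, which would otherwise quench the enolate of step 6 and deactivate the aldehyde as its phenoxide (silyl ether protection).

**Step 6**
Reactants: 7 (4S)-4-(3,4,5-trimethoxybenzyl)oxolan-2-one; 9 4-(tert-butyldimethylsilyloxy)-3,5-dimethoxybenzaldehyde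
Product: 11 (3R,4S)-3-{[4-(tert-butyldimethylsilyloxy)-3,5-dimethoxyphenyl](hydroxy)methyl}-4-(3,4,5-trimethoxybenzyl)oxolan-2-one as a mixture of carbinol epimers, via lithium enolate 10 (not isolated)
Conditions: LiN(iPr)2, THF, −78 °C; then 9, −78 °C; AcOH quench at −78 °C
Reagents that add atoms: none
Why: Kinetic deprotonation at C3, the only enolisable position, gives enolate 10, which adds to the aldehyde on the ring face anti to the C4 benzyl group so that the 3,4-trans aldol should form (aldol addition); the carbinol configuration is left uncontrolled because step 7 destroys it, and C4 is not enolisable and keeps its configuration.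

**Step 7**
Reactants: 11 (3R,4S)-aldol adduct (mixture of carbinol epimers)
Product: 13 (3E,4S)-3-[4-(tert-butyldimethylsilyloxy)-3,5-dimethoxybenzylidene]-4-(3,4,5-trimethoxybenzyl)oxolan-2-one, via mesylate 12 (not isolated)
Conditions: MsCl, Et3N, CH2Cl2, 0 °C; then DBU, 0 °C to rt
Reagents that add atoms: none
Why: Mesylation turns the hydroxyl into a leaving group and DBU removes the acidic C3–H, so both carbinol epimers converge by E1cB elimination through the same enolate on the conjugated arylidene lactone, for which the (E) isomer (aryl anti to the lactone carbonyl) is expected to predominate as the more stable geometry.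

**Step 8**
Reactants: 13 (3E,4S)-silyl-protected arylidene lactone
Product: 14 (3E,4S)-3-(4-hydroxy-3,5-dimethoxybenzylidene)-4-(3,4,5-trimethoxybenzyl)oxolan-2-one
Conditions: Bu4NF, AcOH (1:1), THF, 0 °C
Reagents that add atoms: none
Why: Fluoride attacks silicon and releases the phenol, while AcOH protonates the phenoxide at once so that the base-sensitive arylidene lactone is not exposed to conditions that could shift or isomerise the double bond (fluoride desilylation).

**Compound list**

1 | 3-(3,4,5-trimethoxyphenyl)propanoic acid | COc1cc(CCC(=O)O)cc(OC)c1OC | starting material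
2 | 3-(3,4,5-trimethoxyphenyl)propan-1-ol | COc1cc(CCCO)cc(OC)c1OC | intermediate
3 | 3-(3,4,5-trimethoxyphenyl)propyl 2-bromoacetate | COc1cc(CCCOC(=O)CBr)cc(OC)c1OC | intermediate
4 | 3-(3,4,5-trimethoxyphenyl)propyl 2-[1,2-bis(4-methylbenzenesulfonyl)hydrazin-1-yl]acetate | COc1cc(CCCOC(=O)CN(NS(=O)(=O)c2ccc(C)cc2)S(=O)(=O)c2ccc(C)cc2)cc(OC)c1OC | intermediate (not isolated)
5 | 3-(3,4,5-trimethoxyphenyl)propyl (2E)-2-[2-(4-methylbenzenesulfonyl)hydrazinylidene]acetate | COc1cc(CCCOC(=O)/C=N/NS(=O)(=O)c2ccc(C)cc2)cc(OC)c1OC | intermediate (not isolated)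
6 | 3-(3,4,5-trimethoxyphenyl)propyl 2-diazoacetate | COc1cc(CCCOC(=O)C=[N+]=[N-])cc(OC)c1OC | intermediate
7 | (4S)-4-(3,4,5-trimethoxybenzyl)oxolan-2-one | O=C1OC[C@H](C1)Cc1cc(OC)c(OC)c(OC)c1 | intermediate
8 | syringaldehyde (4-hydroxy-3,5-dimethoxybenzaldehyde) | COc1cc(C=O)cc(OC)c1O | starting material
9 | 4-(tert-butyldimethylsilyloxy)-3,5-dimethoxybenzaldehyde | COc1cc(C=O)cc(OC)c1O[Si](C)(C)C(C)(C)C | intermediate
10 | lithium (4S)-4-(3,4,5-trimethoxybenzyl)-4,5-dihydrofuran-2-olate (lithium enolate of 7) | [Li]OC1=C[C@H](Cc2cc(OC)c(OC)c(OC)c2)CO1 | intermediate (not isolated)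
11 | (3R,4S)-3-{[4-(tert-butyldimethylsilyloxy)-3,5-dimethoxyphenyl](hydroxy)methyl}-4-(3,4,5-trimethoxybenzyl)oxolan-2-one, 3,4-trans, carbinol carbon as a mixture of epimers | COc1cc(C(O)[C@@H]2C(=O)OC[C@H]2Cc2cc(OC)c(OC)c(OC)c2)cc(OC)c1O[Si](C)(C)C(C)(C)C | intermediate
12 | methanesulfonate of 11 at the carbinol oxygen, (3R,4S), carbinol carbon as a mixture of epimers | COc1cc(C(OS(C)(=O)=O)[C@@H]2C(=O)OC[C@H]2Cc2cc(OC)c(OC)c(OC)c2)cc(OC)c1O[Si](C)(C)C(C)(C)C | intermediate (not isolated)
13 | (3E,4S)-3-[4-(tert-butyldimethylsilyloxy)-3,5-dimethoxybenzylidene]-4-(3,4,5-trimethoxybenzyl)oxolan-2-one | COc1cc(/C=C2/C(=O)OC[C@H]2Cc2cc(OC)c(OC)c(OC)c2)cc(OC)c1O[Si](C)(C)C(C)(C)C | intermediate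
14 | (3E,4S)-3-(4-hydroxy-3,5-dimethoxybenzylidene)-4-(3,4,5-trimethoxybenzyl)oxolan-2-one | COc1cc(/C=C2/C(=O)OC[C@H]2Cc2cc(OC)c(OC)c(OC)c2)cc(OC)c1O | target

**Step count.** Total: 8 steps. Longest linear sequence: 7 steps (steps 1, 2, 3, 4, 6, 7, 8); step 5 is a one-step side branch.

**Steps most likely to fail**

Step 4. The catalyst may discriminate the two enantiotopic hydrogens at C2' insufficiently, the carbene may insert at the benzylic methylene, or it may dimerise. The fallback sets out from acid 1 and comes back to the route at 7. It gives up the ring-closing C–H insertion and makes the same C3–C4 bond by auxiliary-controlled enolate alkylation, with the ring closed afterwards at the ester C–O bond. Acid 1 is activated as its pivaloyl mixed anhydride (PivCl, Et3N, LiCl, THF) and coupled with (R)-4-benzyloxazolidin-2-one to give (4R)-4-benzyl-3-[3-(3,4,5-trimethoxyphenyl)propanoyl]oxazolidin-2-one F1. Its sodium (Z)-enolate (NaN(SiMe3)2, THF, −78 °C) should be alkylated by tert-butyl bromoacetate on the face opposite the auxiliary benzyl group to give tert-butyl (3S)-3-{[(4R)-4-benzyl-2-oxooxazolidin-3-yl]carbonyl}-4-(3,4,5-trimethoxyphenyl)butanoate F2. LiBH4 (THF, MeOH, 0 °C) cleaves the imide reductively, with release of the auxiliary, to tert-butyl (3S)-3-(hydroxymethyl)-4-(3,4,5-trimethoxyphenyl)butanoate F3. CF3CO2H in CH2Cl2 then removes the tert-butyl group as isobutene and the hydroxy acid lactonises to 7.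

Step 7. The elimination may give an E/Z mixture, or DBU may deprotonate C4 (the γ-position of the product) and move the double bond into the ring, which would erase the stereocentre. The fallback sets out from 7 and comes back to the route at 13, bypassing aldol 11 and mesylate 12. Lactone 7 is treated with LiN(iPr)2 (2.2 equiv, THF, −78 °C) and ClP(O)(OEt)2; the enol phosphate first formed undergoes a base-induced 1,3-phosphoryl shift from oxygen to carbon to give diethyl [(4R)-2-oxo-4-(3,4,5-trimethoxybenzyl)oxolan-3-yl]phosphonate F4. C4 has the same spatial arrangement as in 7; the descriptor changes only because phosphorus raises the priority of C3. Horner–Wadsworth–Emmons olefination of F4 with aldehyde 9 (KOtBu, THF, 0 °C) should then give 13 directly, with the alkene geometry set in the olefination and not by elimination from a preformed aldol.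

Step 3. The double loss of sulfinate may stop at the hydrazone stage, the diazo ester may decompose on purification, or traces of sulfinate and amidine may be carried over and block the axial sites of the rhodium catalyst in step 4. The fallback sets out from alcohol 2 and comes back to the route at 6. Acetoacetylation with 2,2,6-trimethyl-4H-1,3-dioxin-4-one (xylene, 130 °C) gives 3-(3,4,5-trimethoxyphenyl)propyl 3-oxobutanoate F5. Regitz diazo transfer with 4-acetamidobenzenesulfonyl azide and Et3N in MeCN gives 3-(3,4,5-trimethoxyphenyl)propyl 2-diazo-3-oxobutanoate F6. Deacetylation with LiOH in aqueous THF then gives 6 free of sulfinate and amidine.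

**Further compounds**

F1 | step 4 | (4R)-4-benzyl-3-[3-(3,4,5-trimethoxyphenyl)propanoyl]oxazolidin-2-one | COc1cc(CCC(=O)N2[C@H](Cc3ccccc3)COC2=O)cc(OC)c1OC
F2 | step 4 | tert-butyl (3S)-3-{[(4R)-4-benzyl-2-oxooxazolidin-3-yl]carbonyl}-4-(3,4,5-trimethoxyphenyl)butanoate | COc1cc(C[C@@H](CC(=O)OC(C)(C)C)C(=O)N2[C@H](Cc3ccccc3)COC2=O)cc(OC)c1OC
F3 | step 4 | tert-butyl (3S)-3-(hydroxymethyl)-4-(3,4,5-trimethoxyphenyl)butanoate | COc1cc(C[C@@H](CC(=O)OC(C)(C)C)CO)cc(OC)c1OC
F4 | step 7 | diethyl [(4R)-2-oxo-4-(3,4,5-trimethoxybenzyl)oxolan-3-yl]phosphonate (C3 epimers) | CCOP(=O)(OCC)C1C(=O)OC[C@H]1Cc1cc(OC)c(OC)c(OC)c1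
F5 | step 3 | 3-(3,4,5-trimethoxyphenyl)propyl 3-oxobutanoate | COc1cc(CCCOC(=O)CC(C)=O)cc(OC)c1OC
F6 | step 3 | 3-(3,4,5-trimethoxyphenyl)propyl 2-diazo-3-oxobutanoate | COc1cc(CCCOC(=O)C(=[N+]=[N-])C(C)=O)cc(OC)c1OC
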